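# Proposed synthesis of CNP0236667.1 from (−)-α-pinene: cis-pinonic acid cyclobutane closed by C(sp3)–H arylation

## Analysis of the target

The target is a 2,2a,7,7a-tetrahydro-1H-cyclobuta[a]indene. Benzene ring A (C2b, C3, C4, C5, C6, C6a) is fused to a five-membered ring (C2a, C2b, C6a, C7, C7a), which shares the C2a–C7a bond with a cyclobutane (C1, C2, C2a, C7a).

C1 is quaternary and carries two methyl groups, and C2 carries the 3,4-dihydroxyphenyl ring. Ring A carries the prenyl group at C3, the methoxy group at C4 and the free hydroxyl at C6, so only C5 is unsubstituted.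

There are three contiguous stereocentres, C2 (S), C2a (R) and C7a (S). The hydrogens at C2a and C7a are cis, as the ring fusion demands, and the catechol ring at C2 is trans to the C2a–C2b bond, on the convex face of the bicycle.

The sensitive groups are the catechol (oxidised in air, above all in base), the phenol, the trisubstituted alkene of the prenyl group (acid, hydrogenation, electrophiles) and the strained, doubly benzylic four-membered ring.

The difficulty is twofold. The cyclobutane is fully substituted, with a quaternary carbon between two stereocentres, is needed as one enantiomer, and keeps no functional group that could steer a reagent. Ring A is pentasubstituted with two differentiated oxygens.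

The strategy rests on one observation. C1 with its two methyl groups, C7a with the one-carbon arm C7, the ring methylene C2a and C2 with an exocyclic carbon together are the skeleton of cis-pinonic acid. With that cyclobutane taken from the chiral pool, the one ring bond left is C2b–C2a, between an arene carbon and a cyclobutane CH2.

## Retrosynthetic reasoning

**Protecting groups (22 to 21).** The three phenolic hydroxyls of 22 are uncovered last, from the tris(methoxymethyl) ether 21 by acetal exchange. The catechol is thus never exposed to base, oxidants or metals. One acetal type on all three oxygens means one final operation. A benzyl ether at C6–O would have to be hydrogenolysed before the prenyl group is present, leaving a free phenol in the last C–C coupling.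

**C3–prenyl bond (21 to 20 to 19).** The prenyl alkene would not survive the hot palladium step, the radical step or an electrophilic halogenation, so it is attached late. In 19, C3 is para to the C6 oxygen and ortho to the C4 methoxy group, while C5 lies between the two oxygens. Electrophilic bromination should therefore mark C3 (20), and a linear-selective allyl–aryl coupling turns the bromide into the prenyl group. The forward steps must distinguish C3 from C5 and from the less activated catechol ring, and must deliver the allyl unit through its primary carbon.

**C2–aryl bond (19 to 14 and 18).** The carbon that pinene leaves on C2 is a carboxyl group, so the cut is made there. The redox-active ester 14 gives a C2 radical, and the arylzinc 18 (from bromide 16, from 15) supplies the catechol ring. Doing this after the tricycle is closed is deliberate. In the bicycle the radical is attacked on the convex face, anti to the C2a–C2b bond, which is the configuration of the target. On the monocyclic cyclobutane no such bias exists. The original configuration at C2 is erased here, so nothing before this point depends on it. 14 comes from acid 13 and ester 12.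

**C2b–C2a bond (12 to 11), the key disconnection.** Cutting the bond between the arene and the cyclobutane leaves an aryl bromide and an unactivated ring CH2 in 11. The forward reaction is a palladium-catalysed C–H arylation. It has to choose the C2a hydrogen that is cis to the C7 arm, which makes the cis ring fusion and fixes C2a from C7a. Cutting C2a–C7a or C2–C2a instead would mean building the four-membered ring and discarding the chiral-pool cyclobutane.

**C6a–C7 bond (11 to 10 and 9).** The arm carbon C7 is joined to the arene by a Negishi coupling of the alkylzinc iodide 10 (from iodide 6) with aryl iodide 9. The bromine of 9 must survive for the key step, and palladium discriminates C–I from C–Br reliably. A two-electron organozinc is preferred to a radical coupling at C7, because a radical on the carbon next to the cyclobutane could open the ring, and because nickel catalysts for radical couplings also attack aryl bromides.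

**Arene fragment (9 to 8 to 7).** In 7 the two oxygens are already differentiated as OH and OMe. The iodine has to enter between the hydroxyl and the bromine, para to the methoxy group (8), and the hydroxyl is then capped (9).

**Cyclobutane fragment (6 to 5 to 4 to 3 to 2 to 1).** The arm of 2 has one carbon too many and the acetyl group has to become a carboxyl. Haloform cleavage gives diacid 3, and double esterification gives 4. Only the unhindered arm ester is saponified (5), and iododecarboxylation shortens the arm to CH2I (6). Acid 2 is the cleavage product of (1S,5S)-α-pinene 1. C7a carries no acidic hydrogen anywhere in this sequence, so the absolute configuration of the whole route is safe.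

## Alternatives that were turned down

**Alternative 1: ring A and the five-membered ring by alkyne cyclotrimerisation.**
- *Disconnection.* Ring A is taken apart at C6a–C2b, C5–C6 and C3–C4.
- *Forward key step.* The cyclobutane diyne A1 (an alkynylboronate arm on C7a, a prenyl-bearing alkyne arm on C2a) and methoxyacetylene A2 are joined by a ruthenium catalyst in a [2+2+2] reaction. It closes the benzene ring and the five-membered ring together and gives the arylboronate A3, whose boron would then be oxidised to the C6 hydroxyl.
- *For.* The arene is built convergently, and prenyl, methoxy and the oxygen precursor arrive in the ring-forming step. On this point it is stronger than the chosen route, which spends two late steps on C3 and relies on a regioselective bromination.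
- *Against.* A1 already contains the whole stereochemical problem: a cyclobutane with three contiguous stereocentres, a quaternary carbon, two different alkynyl arms cis and an aryl group trans. The alternative offers no way to make it. The orientation of A2 in the metallacycle (methoxy next to the prenyl-bearing carbon, not next to boron) is governed by small steric differences. A2 is volatile and polymerises, and the prenyl alkene of A1 can enter the metallacycle.
- *Comparison.* The chosen strategy takes C7a from pinene and derives C2a and C2 from it by ring fusion and convexity. A1 would cost at least as many steps as the whole chosen route to 19.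

**Alternative 2: cyclobutanone by ring expansion of a cyclopropane.**
- *Disconnection.* C2a–C2.
- *Forward key step.* The indane-fused arylidenecyclopropane A4 is epoxidised with a peracid. The spiro-epoxide ionises at the benzylic carbon C2 and C2a migrates, which gives the 2-arylcyclobutanone A5 with the aryl group exo after equilibration.
- *For.* The bicyclic skeleton is reached quickly, and the C2 configuration is set by thermodynamic control at an epimerisable α-carbon. That is arguably more certain than the kinetic radical capture of step 13.
- *Against.* A5 has a carbonyl group where the target has C(CH3)2. Geminal dimethylation of a hindered, enolisable, strained cyclobutanone needs strong Lewis-acidic methyl-transfer reagents that the acetal and silyl ethers and the epimerisable C2 will not tolerate, or several steps through an alkene. The absolute configuration of A4 would have to come from an enantioselective carbene transfer, for which no controlling element is at hand. Migration of C7a instead of C2a is possible, and the C3 prenyl group is still missing.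
- *Comparison.* In the chosen route the gem-dimethyl group and the absolute configuration are part of the starting material.

**Alternative 3: transannular enolate alkylation.**
- *Disconnection.* C2a–C7a.
- *Forward key step.* The benzocycloheptenone A6, with the ketone at C7 and a benzylic bromide at C2a, is deprotonated at C7a. The enolate displaces bromide across the ring with inversion and gives the tricyclic ketone A7, closing the four- and five-membered rings with one bond.
- *For.* One bond makes two rings. The C7 carbonyl next to the C6 methoxy group would allow chelation-assisted cleavage of that ether alone, which differentiates the two ring A oxygens more cleanly than the chosen route's regioselective iodination of 7.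
- *Against.* Closing a cyclobutane by enolate alkylation is among the slowest ring closures. The leaving group sits on a secondary benzylic carbon with a hydrogen at C2, so elimination to a stilbene-like alkene conjugated with both arenes, and ionisation with loss of configuration, should win. O-alkylation of the aryl ketone enolate also competes. A6 needs its two stereocentres made enantioselectively, and after A7 the ketone must be removed, one ether cleaved and the prenyl group introduced.
- *Comparison.* The chosen ring closure runs through a favourable six-membered palladacycle on a substrate whose configuration is inherited, and the oxygens are differentiated from the first arene intermediate.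

Key step: step 9

## Route

Assumption: in step 6 iodine is taken to enter ortho to the hydroxyl and para to the methoxy group of 7, as it does with 3-methoxyphenol under the same conditions; the position would be confirmed by NOE before 8 is used.

Step 1
Reactants: 1 (1S,5S)-(−)-α-pinene
Product: 2 (1R,3R)-cis-pinonic acid, 2-[(1R,3R)-3-acetyl-2,2-dimethylcyclobutyl]acetic acid
Conditions: RuCl3·xH2O (2 mol%), NaIO4 (4 equiv), MeCN/EtOAc/H2O, 0 °C to rt
Reagents that add atoms: sodium periodate, [Na+].[O-]I(=O)(=O)=O
Why: Oxidative cleavage of the trisubstituted alkene by catalytic RuO4 gives the methyl ketone and the carboxylic acid; no ring stereocentre is touched, so the cis arrangement and absolute configuration of 1 are carried over (the descriptors change from S,S to R,R only because the substituent priorities change).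

Step 2
Reactants: 2 (1R,3R)-cis-pinonic acid
Product: 3 cis-pinic acid, (1R,3R)-3-(carboxymethyl)-2,2-dimethylcyclobutane-1-carboxylic acid
Conditions: Br2, NaOH, H2O/1,4-dioxane, 0 °C to rt; then aq. HCl
Reagents that add atoms: sodium hydroxide, [Na+].[OH-]
Why: Haloform reaction: the methyl ketone is tribrominated and cleaved by hydroxide to the carboxylate. Partial epimerisation of the ring carbon α to the ketone would be harmless, because that carbon (C2 of the target) becomes a radical in step 13, and C7a has no acidic hydrogen.

Step 3
Reactants: 3 cis-pinic acid
Product: 4 dimethyl cis-pinate, methyl (1R,3R)-3-(2-methoxy-2-oxoethyl)-2,2-dimethylcyclobutane-1-carboxylate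
Conditions: MeOH, H2SO4 (cat.), reflux
Reagents that add atoms: methanol, CO
Why: Fischer esterification of both carboxyl groups under acid, where neither stereocentre can epimerise.

Step 4
Reactants: 4 dimethyl cis-pinate
Product: 5 2-[(1R,3R)-3-(methoxycarbonyl)-2,2-dimethylcyclobutyl]acetic acid
Conditions: LiOH·H2O (1.05 equiv), THF/H2O, 0 °C; then aq. HCl
Reagents that add atoms: lithium hydroxide, [Li+].[OH-]
Why: Kinetically selective saponification: the CH2CO2CH3 ester is unhindered, whereas the ring ester sits on a carbon next to the quaternary C(CH3)2 and is attacked much more slowly, so one equivalent of hydroxide at 0 °C should stop at the half-ester.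

Step 5
Reactants: 5 2-[(1R,3R)-3-(methoxycarbonyl)-2,2-dimethylcyclobutyl]acetic acid
Product: 6 methyl (1R,3S)-3-(iodomethyl)-2,2-dimethylcyclobutane-1-carboxylate
Conditions: PhI(OAc)2, I2, 1,2-dichloroethane, hν (tungsten lamp), 60 °C
Reagents that add atoms: iodine, II
Why: Hunsdiecker-type iododecarboxylation: O–I homolysis and loss of CO2 give the primary radical at C7, which iodine traps at a diffusion-controlled rate, far faster than opening of the neighbouring cyclobutane. No arene that could be iodinated is present yet, and C7a is not involved (its descriptor changes only by priority).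

Step 6
Reactants: 7 3-bromo-5-methoxyphenol
Product: 8 3-bromo-2-iodo-5-methoxyphenol
Conditions: I2 (1.0 equiv), NaHCO3, THF/H2O, 0 °C to rt
Reagents that add atoms: iodine, II
Why: Electrophilic iodination of the phenoxide: the carbon ortho to O− and para to OCH3 should be attacked, as in 3-methoxyphenol under these conditions, the carbon between the two oxygens being the least reactive. One equivalent of iodine limits double iodination.

Step 7
Reactants: 8 3-bromo-2-iodo-5-methoxyphenol
Product: 9 1-bromo-2-iodo-5-methoxy-3-(methoxymethoxy)benzene
Conditions: MOMCl, iPr2NEt, CH2Cl2, 0 °C to rt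
Reagents that add atoms: chloromethyl methyl ether, COCCl
Why: O-alkylation of the phenol to the methoxymethyl ether, which is stable to organozinc reagents, carbonate at 140 °C, hydroxide and radicals, and is removed together with the catechol ethers in step 16.

Step 8
Reactants: 6 methyl (1R,3S)-3-(iodomethyl)-2,2-dimethylcyclobutane-1-carboxylate; 9 1-bromo-2-iodo-5-methoxy-3-(methoxymethoxy)benzene
Product: 11 methyl (1R,3R)-3-{[2-bromo-4-methoxy-6-(methoxymethoxy)phenyl]methyl}-2,2-dimethylcyclobutane-1-carboxylate, via alkylzinc iodide 10 (not isolated)
Conditions: Zn dust (activated with TMSCl and BrCH2CH2Br), DMA, 40 °C; then 9 (1.3 equiv), Pd2(dba)3 (2.5 mol%), SPhos (10 mol%), 25 to 45 °C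
Reagents that add atoms: none
Why: Negishi coupling: zinc inserts into the primary C–I bond to give 10, which tolerates the ester. Zerovalent palladium adds to the C–I bond of 9 much faster than to its C–Br bond, and the biaryl phosphine accommodates the two ortho substituents. The excess of 9 keeps the bromide of 11 out of the catalytic cycle, and no stereocentre is at a reacting carbon.

Step 9
Reactants: 11 methyl (1R,3R)-3-{[2-bromo-4-methoxy-6-(methoxymethoxy)phenyl]methyl}-2,2-dimethylcyclobutane-1-carboxylate
Product: 12 methyl (2R,2aR,7aS)-4-methoxy-6-(methoxymethoxy)-1,1-dimethyl-2,2a,7,7a-tetrahydro-1H-cyclobuta[a]indene-2-carboxylate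
Conditions: Pd(OAc)2 (10 mol%), PCy3·HBF4 (20 mol%), Cs2CO3 (1.5 equiv), PivOH (30 mol%), mesitylene, 140 °C
Reagents that add atoms: none
Why: Zerovalent palladium, formed from Pd(OAc)2 and PCy3, adds oxidatively to the C2b–Br bond; bromide is exchanged for pivalate, which removes the C2a hydrogen cis to the C7 arm by concerted metalation–deprotonation through a six-membered palladacycle (Pd, C2b, C6a, C7, C7a, C2a), and C–C reductive elimination forms C2b–C2a. The closest known reaction type is the palladium-catalysed intramolecular C(sp3)–H arylation of 2-alkylaryl bromides to indanes, established for methyl and ring methylene C–H bonds, cyclopropane C–H bonds included; a cyclobutane C–H bond has raised s-character and should behave likewise. The five-membered ring is closed by reductive elimination from that palladacycle (formally a 5-exo closure onto C2a) and can only be cis-fused to the four-membered ring. The new stereocentre C2a is therefore controlled by C7a alone: the tether reaches only the hydrogen on the face of the C7 arm, which gives 2aR. The step needs site selectivity for C2a–H over the methyl C–H bonds at C1 and over C7a–H: the methyl groups would require a seven-membered palladacycle, C7a–H is a tertiary C–H that would lead to a strained spiro-benzocyclobutene, and the two ether groups are meta to palladium and out of reach. Reductive elimination from the diorganopalladium is expected to outrun β-hydride elimination, which would have to form a cyclobutene. The ester is inert, and its epimerisation at C2 under carbonate would be without consequence.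

Step 10
Reactants: 12 methyl (2R,2aR,7aS)-4-methoxy-6-(methoxymethoxy)-1,1-dimethyl-2,2a,7,7a-tetrahydro-1H-cyclobuta[a]indene-2-carboxylate
Product: 13 (2R,2aR,7aS)-4-methoxy-6-(methoxymethoxy)-1,1-dimethyl-2,2a,7,7a-tetrahydro-1H-cyclobuta[a]indene-2-carboxylic acid
Conditions: LiOH·H2O (10 equiv), THF/MeOH/H2O, 60 °C; then aq. HCl to pH 4, 0 °C
Reagents that add atoms: lithium hydroxide, [Li+].[OH-]
Why: Saponification of a hindered ester (endo, next to the quaternary carbon) needs excess hydroxide and heat. Epimerisation at C2 under these conditions is harmless because C2 is made planar in step 13, and the acetal and aryl ethers are stable to base and to the brief cold acidification.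

Step 11
Reactants: 13 (2R,2aR,7aS)-4-methoxy-6-(methoxymethoxy)-1,1-dimethyl-2,2a,7,7a-tetrahydro-1H-cyclobuta[a]indene-2-carboxylic acid
Product: 14 4,5,6,7-tetrachloro-1,3-dioxoisoindolin-2-yl (2R,2aR,7aS)-4-methoxy-6-(methoxymethoxy)-1,1-dimethyl-2,2a,7,7a-tetrahydro-1H-cyclobuta[a]indene-2-carboxylate
Conditions: N-hydroxytetrachlorophthalimide, DIC, DMAP (cat.), CH2Cl2, rt
Reagents that add atoms: N-hydroxytetrachlorophthalimide, ON1C(=O)c2c(Cl)c(Cl)c(Cl)c(Cl)c2C1=O
Why: Carbodiimide (Steglich-type) esterification gives the redox-active ester, which is isolated by rapid filtration so that the hindered acid is fully activated before the coupling.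

Step 12
Reactants: 15 4-bromocatechol
Product: 16 4-bromo-1,2-bis(methoxymethoxy)benzene
Conditions: MOMCl (2.5 equiv), iPr2NEt, CH2Cl2, 0 °C to rt
Reagents that add atoms: chloromethyl methyl ether, COCCl
Why: Double O-alkylation masks the oxidation-prone catechol as a bis-acetal that survives magnesium, zinc, nickel, N-bromosuccinimide and palladium and is cleaved by mild acid.

Step 13
Reactants: 14 4,5,6,7-tetrachloro-1,3-dioxoisoindolin-2-yl (2R,2aR,7aS)-4-methoxy-6-(methoxymethoxy)-1,1-dimethyl-2,2a,7,7a-tetrahydro-1H-cyclobuta[a]indene-2-carboxylate; 16 4-bromo-1,2-bis(methoxymethoxy)benzene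
Product: 19 (2S,2aR,7aS)-2-[3,4-bis(methoxymethoxy)phenyl]-4-methoxy-6-(methoxymethoxy)-1,1-dimethyl-2,2a,7,7a-tetrahydro-1H-cyclobuta[a]indene, via arylmagnesium bromide 17 (not isolated), via arylzinc chloride 18 (not isolated)
Conditions: Mg, LiCl, THF, rt; ZnCl2; then 14, NiCl2·glyme (20 mol%), 4,4′-di-tert-butyl-2,2′-bipyridine (40 mol%), THF/DMF, rt
Reagents that add atoms: none
Why: Nickel-catalysed decarboxylative Negishi arylation of a secondary redox-active ester: electron transfer from low-valent nickel releases CO2 and the phthalimide anion and leaves a cyclobutyl radical at C2, which the arylnickel species captures before C–C reductive elimination. The aryl group is delivered to the convex face, anti to the C2a–C2b bond and away from ring A, which sets C2 as S whatever its configuration in 14.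

Step 14
Reactants: 19 (2S,2aR,7aS)-2-[3,4-bis(methoxymethoxy)phenyl]-4-methoxy-6-(methoxymethoxy)-1,1-dimethyl-2,2a,7,7a-tetrahydro-1H-cyclobuta[a]indene
Product: 20 (2S,2aR,7aS)-2-[3,4-bis(methoxymethoxy)phenyl]-3-bromo-4-methoxy-6-(methoxymethoxy)-1,1-dimethyl-2,2a,7,7a-tetrahydro-1H-cyclobuta[a]indene
Conditions: NBS (1.0 equiv), MeCN, −20 to 0 °C
Reagents that add atoms: N-bromosuccinimide, O=C1CCC(=O)N1Br
Why: Electrophilic aromatic bromination: C3 is para to the C6 oxygen and ortho to the C4 methoxy group, whereas C5 lies between the two oxygens and is the less reactive site of a 1,3-dioxygenated benzene. The catechol ring lacks this cooperative meta-dioxygen activation and should react far more slowly at low temperature with one equivalent.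

Step 15
Reactants: 20 (2S,2aR,7aS)-2-[3,4-bis(methoxymethoxy)phenyl]-3-bromo-4-methoxy-6-(methoxymethoxy)-1,1-dimethyl-2,2a,7,7a-tetrahydro-1H-cyclobuta[a]indene
Product: 21 (2S,2aR,7aS)-2-[3,4-bis(methoxymethoxy)phenyl]-4-methoxy-6-(methoxymethoxy)-1,1-dimethyl-3-(3-methylbut-2-en-1-yl)-2,2a,7,7a-tetrahydro-1H-cyclobuta[a]indene
Conditions: prenylzinc bromide·LiCl (from prenyl bromide, Zn, LiCl, THF; 1.5 equiv), Pd(OAc)2 (3 mol%), CPhos (6 mol%), THF, rt to 40 °C
Reagents that add atoms: 3-methylbut-2-en-1-ylzinc bromide, CC(C)=CC[Zn]Br
Why: Negishi coupling of an allylic zinc halide: with the bulky biaryl phosphine, reductive elimination takes place from the less hindered primary allyl terminus and gives the linear prenyl arene. The substrate carries no acidic hydrogen and no other halide.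

Step 16
Reactants: 21 (2S,2aR,7aS)-2-[3,4-bis(methoxymethoxy)phenyl]-4-methoxy-6-(methoxymethoxy)-1,1-dimethyl-3-(3-methylbut-2-en-1-yl)-2,2a,7,7a-tetrahydro-1H-cyclobuta[a]indene
Product: 22 4-[(2S,2aR,7aS)-6-hydroxy-4-methoxy-1,1-dimethyl-3-(3-methylbut-2-en-1-yl)-2,2a,7,7a-tetrahydro-1H-cyclobuta[a]inden-2-yl]benzene-1,2-diol (target)
Conditions: 3 M HCl in MeOH, degassed, argon, rt to 40 °C
Reagents that add atoms: none
Why: Acid-catalysed acetal exchange with methanol removes the three methoxymethyl groups as dimethoxymethane. The prenyl group has no free ortho hydroxyl (C4 is a methyl ether), so chroman formation is excluded, and the mild acid and exclusion of air should spare the alkene and the catechol.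

## Compound list

1 | (1S,5S)-(−)-α-pinene | CC1=CC[C@H]2C[C@@H]1C2(C)C | starting material
2 | (1R,3R)-cis-pinonic acid, 2-[(1R,3R)-3-acetyl-2,2-dimethylcyclobutyl]acetic acid | CC(=O)[C@@H]1C[C@H](CC(O)=O)C1(C)C | intermediate
3 | cis-pinic acid, (1R,3R)-3-(carboxymethyl)-2,2-dimethylcyclobutane-1-carboxylic acid | OC(=O)[C@@H]1C[C@H](CC(O)=O)C1(C)C | intermediate
4 | methyl (1R,3R)-3-(2-methoxy-2-oxoethyl)-2,2-dimethylcyclobutane-1-carboxylate | COC(=O)[C@@H]1C[C@H](CC(=O)OC)C1(C)C | intermediate
5 | 2-[(1R,3R)-3-(methoxycarbonyl)-2,2-dimethylcyclobutyl]acetic acid | COC(=O)[C@@H]1C[C@H](CC(O)=O)C1(C)C | intermediate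
6 | methyl (1R,3S)-3-(iodomethyl)-2,2-dimethylcyclobutane-1-carboxylate | COC(=O)[C@@H]1C[C@H](CI)C1(C)C | intermediate
7 | 3-bromo-5-methoxyphenol | COc1cc(O)cc(Br)c1 | starting material
8 | 3-bromo-2-iodo-5-methoxyphenol | COc1cc(O)c(I)c(Br)c1 | intermediate
9 | 1-bromo-2-iodo-5-methoxy-3-(methoxymethoxy)benzene | COCOc1cc(OC)cc(Br)c1I | intermediate
10 | {[(1S,3R)-3-(methoxycarbonyl)-2,2-dimethylcyclobutyl]methyl}zinc iodide | COC(=O)[C@@H]1C[C@H](C[Zn]I)C1(C)C | intermediate (not isolated)
11 | methyl (1R,3R)-3-{[2-bromo-4-methoxy-6-(methoxymethoxy)phenyl]methyl}-2,2-dimethylcyclobutane-1-carboxylate | COCOc1cc(OC)cc(Br)c1C[C@H]1C[C@@H](C(=O)OC)C1(C)C | intermediate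
12 | methyl (2R,2aR,7aS)-4-methoxy-6-(methoxymethoxy)-1,1-dimethyl-2,2a,7,7a-tetrahydro-1H-cyclobuta[a]indene-2-carboxylate | COc1cc(OCOC)c2c(c1)[C@@H]1[C@H](C2)C(C)(C)[C@@H]1C(=O)OC | intermediate
13 | (2R,2aR,7aS)-4-methoxy-6-(methoxymethoxy)-1,1-dimethyl-2,2a,7,7a-tetrahydro-1H-cyclobuta[a]indene-2-carboxylic acid | COc1cc(OCOC)c2c(c1)[C@@H]1[C@H](C2)C(C)(C)[C@@H]1C(O)=O | intermediate
14 | 4,5,6,7-tetrachloro-1,3-dioxoisoindolin-2-yl (2R,2aR,7aS)-4-methoxy-6-(methoxymethoxy)-1,1-dimethyl-2,2a,7,7a-tetrahydro-1H-cyclobuta[a]indene-2-carboxylate | COc1cc(OCOC)c2c(c1)[C@@H]1[C@H](C2)C(C)(C)[C@@H]1C(=O)ON1C(=O)c2c(Cl)c(Cl)c(Cl)c(Cl)c2C1=O | intermediate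
15 | 4-bromocatechol | Oc1ccc(Br)cc1O | starting material
16 | 4-bromo-1,2-bis(methoxymethoxy)benzene | COCOc1ccc(Br)cc1OCOC | intermediate
17 | [3,4-bis(methoxymethoxy)phenyl]magnesium bromide | COCOc1ccc([Mg]Br)cc1OCOC | intermediate (not isolated)
18 | [3,4-bis(methoxymethoxy)phenyl]zinc chloride | COCOc1ccc([Zn]Cl)cc1OCOC | intermediate (not isolated)
19 | (2S,2aR,7aS)-2-[3,4-bis(methoxymethoxy)phenyl]-4-methoxy-6-(methoxymethoxy)-1,1-dimethyl-2,2a,7,7a-tetrahydro-1H-cyclobuta[a]indene | COc1cc(OCOC)c2c(c1)[C@@H]1[C@H](C2)C(C)(C)[C@H]1c1ccc(OCOC)c(OCOC)c1 | intermediate
20 | (2S,2aR,7aS)-2-[3,4-bis(methoxymethoxy)phenyl]-3-bromo-4-methoxy-6-(methoxymethoxy)-1,1-dimethyl-2,2a,7,7a-tetrahydro-1H-cyclobuta[a]indene | COc1cc(OCOC)c2c(c1Br)[C@@H]1[C@H](C2)C(C)(C)[C@H]1c1ccc(OCOC)c(OCOC)c1 | intermediate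
21 | (2S,2aR,7aS)-2-[3,4-bis(methoxymethoxy)phenyl]-4-methoxy-6-(methoxymethoxy)-1,1-dimethyl-3-(3-methylbut-2-en-1-yl)-2,2a,7,7a-tetrahydro-1H-cyclobuta[a]indene | COc1cc(OCOC)c2c(c1CC=C(C)C)[C@@H]1[C@H](C2)C(C)(C)[C@H]1c1ccc(OCOC)c(OCOC)c1 | intermediate
22 | 4-[(2S,2aR,7aS)-6-hydroxy-4-methoxy-1,1-dimethyl-3-(3-methylbut-2-en-1-yl)-2,2a,7,7a-tetrahydro-1H-cyclobuta[a]inden-2-yl]benzene-1,2-diol | COc1cc(O)c2c(c1CC=C(C)C)[C@@H]1[C@H](C2)C(C)(C)[C@H]1c1ccc(O)c(O)c1 | target

## Step count and least certain steps

Total step count: 16. Longest linear sequence: 13 steps (steps 1–5, 8–11 and 13–16, from 1 to 22). The arene fragment (steps 6, 7) and the catechol fragment (step 12) are made in parallel.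

**Step 9 (key step).** The most likely failure is palladation at the wrong C–H bond or loss of bromine without ring closure. Methyl C–H bonds are intrinsically easier to cleave by concerted metalation–deprotonation than methylene ones, the methyl group at C1 on the face of the arm is also within reach (through a seven-membered palladacycle), and the cis ester at C2 crowds the C2a hydrogen. The fallback sets out from 11 and forms the same bond by a radical conjugate addition. Deprotonation with LDA and selenation with PhSeBr would give the α-phenylselanyl ester F1. Oxidation with H2O2 and syn-elimination, which can only run towards C2a because C1 is quaternary, would give the cyclobutene ester F2. The aryl radical generated at C2b with Bu3SnH and AIBN at 80 °C should add 5-exo-trig to C2a, the β-carbon of the strained unsaturated ester, and necessarily on the face of the C7 arm. Hydrogen transfer to the C2 radical would give 12 together with its C2 epimer F3. Both are carried on, since C2 is made planar in step 13. The fallback returns to the route at 12.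

**Step 6.** Iodination may occur at the wrong carbon (para to the hydroxyl, between bromine and methoxy), which would end with the two oxygen functions exchanged, or twice; the orienting effects of the two oxygens are close. The fallback sets out from 7 and fixes the regiochemistry by symmetry and chelation:
- O-methylation (MeI, K2CO3) gives 1-bromo-3,5-dimethoxybenzene F4, in which the two reactive positions are equivalent.
- Vilsmeier–Haack formylation (POCl3, DMF) gives 2-bromo-4,6-dimethoxybenzaldehyde F5.
- BCl3 cleaves only the methyl ether ortho to the aldehyde, through the chelate, and gives 2-bromo-6-hydroxy-4-methoxybenzaldehyde F6.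
- MOMCl and iPr2NEt give 2-bromo-4-methoxy-6-(methoxymethoxy)benzaldehyde F7.
- Pinnick oxidation gives 2-bromo-4-methoxy-6-(methoxymethoxy)benzoic acid F8.
- Iododecarboxylation of this electron-rich, doubly ortho-substituted benzoic acid (I2, K3PO4, MeCN, 100 °C) gives 9, where the fallback returns to the route.

**Step 8.** Palladium may insert into the C–Br bond of 9 or of 11 (double coupling, oligomers), or transmetalation at the doubly ortho-substituted arylpalladium may be slow and lead to reduction of the iodide. The fallback sets out from 5 and 9 and reverses the roles of the partners. Acid 5 is converted with N-hydroxytetrachlorophthalimide and DIC into the redox-active ester F9. Zinc insertion into the C–I bond of 9 (Zn, LiCl, THF) gives the arylzinc iodide F10. An iron-catalysed decarboxylative Negishi coupling (Fe(acac)3, 1,2-bis(diphenylphosphino)benzene, THF) joins the two to 11, where it returns to the route. No zerovalent palladium is present, and iron catalysts of this kind leave aryl bromides untouched. The price is a free radical at C7 next to the cyclobutane.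

**Step 13.** The hindered activated ester may be consumed by the arylzinc reagent or by reduction faster than the nickel cycle turns over, because capture of a neopentyl-type secondary radical is slow. The fallback sets out from 13 and 16 and uses neither an activated ester nor an organometallic reagent: a decarboxylative arylation by combined photoredox and nickel catalysis ([Ir{dF(CF3)ppy}2(dtbbpy)]PF6, NiCl2·glyme, 4,4′-di-tert-butyl-2,2′-bipyridine, Cs2CO3, DMF, blue light). The radical is formed by oxidation of the carboxylate, and the aryl bromide enters by oxidative addition to nickel. The convex-face argument is unchanged, and the fallback returns to the route at 19.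

**Step 15.** The allyl unit may be transferred through its tertiary terminus (reverse-prenyl isomer), or oxidative addition may stall at a bromide flanked by the methoxy group and the ring fusion on an electron-rich ring. The fallback sets out from 20 and is anionic. Bromine–lithium exchange (n-BuLi, THF, −78 °C) gives the C3 aryllithium F11, which is allylated with prenyl bromide in the presence of catalytic CuBr·SMe2, where substitution at the primary carbon is expected. It returns to the route at 21.

## Further compounds

F1 | step 9 | methyl (3S)-3-{[2-bromo-4-methoxy-6-(methoxymethoxy)phenyl]methyl}-2,2-dimethyl-1-(phenylselanyl)cyclobutane-1-carboxylate (both epimers at C1) | COC(=O)C1([Se]c2ccccc2)C[C@H](Cc2c(Br)cc(OC)cc2OCOC)C1(C)C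
F2 | step 9 | methyl (3S)-3-{[2-bromo-4-methoxy-6-(methoxymethoxy)phenyl]methyl}-4,4-dimethylcyclobut-1-ene-1-carboxylate | COC(=O)C1=C[C@H](Cc2c(Br)cc(OC)cc2OCOC)C1(C)C
F3 | step 9 | methyl (2S,2aR,7aS)-4-methoxy-6-(methoxymethoxy)-1,1-dimethyl-2,2a,7,7a-tetrahydro-1H-cyclobuta[a]indene-2-carboxylate | COc1cc(OCOC)c2c(c1)[C@@H]1[C@H](C2)C(C)(C)[C@H]1C(=O)OC
F4 | step 6 | 1-bromo-3,5-dimethoxybenzene | COc1cc(OC)cc(Br)c1
F5 | step 6 | 2-bromo-4,6-dimethoxybenzaldehyde | COc1cc(OC)c(C=O)c(Br)c1
F6 | step 6 | 2-bromo-6-hydroxy-4-methoxybenzaldehyde | COc1cc(O)c(C=O)c(Br)c1
F7 | step 6 | 2-bromo-4-methoxy-6-(methoxymethoxy)benzaldehyde | COCOc1cc(OC)cc(Br)c1C=O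
F8 | step 6 | 2-bromo-4-methoxy-6-(methoxymethoxy)benzoic acid | COCOc1cc(OC)cc(Br)c1C(O)=O
F9 | step 8 | 4,5,6,7-tetrachloro-1,3-dioxoisoindolin-2-yl 2-[(1R,3R)-3-(methoxycarbonyl)-2,2-dimethylcyclobutyl]acetate | COC(=O)[C@@H]1C[C@H](CC(=O)ON2C(=O)c3c(Cl)c(Cl)c(Cl)c(Cl)c3C2=O)C1(C)C
F10 | step 8 | [2-bromo-4-methoxy-6-(methoxymethoxy)phenyl]zinc iodide | COCOc1cc(OC)cc(Br)c1[Zn]I
F0 | step 13 | none | none
F11 | step 15 | {(2S,2aR,7aS)-2-[3,4-bis(methoxymethoxy)phenyl]-4-methoxy-6-(methoxymethoxy)-1,1-dimethyl-2,2a,7,7a-tetrahydro-1H-cyclobuta[a]inden-3-yl}lithium | COc1cc(OCOC)c2c(c1[Li])[C@@H]1[C@H](C2)C(C)(C)[C@H]1c1ccc(OCOC)c(OCOC)c1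
A1 | alternative 1 | cyclobutane diyne: 2-[3,4-bis(methoxymethoxy)phenyl]-3,3-dimethyl-1-(5-methylhex-4-en-1-yn-1-yl)-4-[3-(4,4,5,5-tetramethyl-1,3,2-dioxaborolan-2-yl)prop-2-yn-1-yl]cyclobutane, configured as in the target | CC(C)=CCC#C[C@@H]1[C@H](CC#CB2OC(C)(C)C(C)(C)O2)C(C)(C)[C@H]1c1ccc(OCOC)c(OCOC)c1
A2 | alternative 1 | methoxyacetylene | COC#C
A3 | alternative 1 | C6 pinacolboronate of the target skeleton, catechol as bis(methoxymethyl) ether | COc1cc(B3OC(C)(C)C(C)(C)O3)c2c(c1CC=C(C)C)[C@@H]1[C@H](C2)C(C)(C)[C@H]1c1ccc(OCOC)c(OCOC)c1
A4 | alternative 2 | (E)-1-[3,4-bis(methoxymethoxy)benzylidene]-5-(tert-butyldimethylsilyloxy)-3-methoxy-1,1a,6,6a-tetrahydrocyclopropa[a]indene | COc1cc(O[Si](C)(C)C(C)(C)C)c2c(c1)[C@@H]1[C@H](C2)/C1=C\c1ccc(OCOC)c(OCOC)c1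
A5 | alternative 2 | 2-[3,4-bis(methoxymethoxy)phenyl]-6-(tert-butyldimethylsilyloxy)-4-methoxy-2,2a,7,7a-tetrahydro-1H-cyclobuta[a]inden-1-one, aryl group exo | COc1cc(O[Si](C)(C)C(C)(C)C)c2c(c1)[C@@H]1[C@H](C2)C(=O)[C@H]1c1ccc(OCOC)c(OCOC)c1
A6 | alternative 3 | 5-bromo-6-[3,4-bis(methoxymethoxy)phenyl]-1,3-dimethoxy-7,7-dimethyl-5,6,7,8-tetrahydro-9H-benzo[7]annulen-9-one | COc1cc(OC)c2c(c1)[C@@H](Br)[C@H](c1ccc(OCOC)c(OCOC)c1)C(C)(C)CC2=O
A7 | alternative 3 | 2-[3,4-bis(methoxymethoxy)phenyl]-4,6-dimethoxy-1,1-dimethyl-1,2,2a,7a-tetrahydro-7H-cyclobuta[a]inden-7-one | COc1cc(OC)c2c(c1)[C@@H]1[C@H](C2=O)C(C)(C)[C@H]1c1ccc(OCOC)c(OCOC)c1
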